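## Retrosynthetic overview

1. The target comes from allyl 18-acetoxy-3β-hydroxylabda-8(17),13E-dien-15-oate by radical removal of the C3 hydroxyl, which serves only as a stereochemical control element, followed by deallylation.
2. Both rings come from one radical polyene cascade of an acyclic epoxy acetate, folded as in the copalyl diphosphate cyclisation. C4–C5 closes ring A first, C10–C9 closes ring B second, and loss of a C17 hydrogen gives the exocyclic alkene.
3. The epoxy acetate comes from hydroxyl-directed asymmetric epoxidation and acetylation of the ω-(E)-allylic alcohol, itself made by SeO2 oxidation of allyl geranylgeranoate. This oxygen becomes the C18 acetate.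
4. Allyl geranylgeranoate comes from a Horner–Wadsworth–Emmons reaction of (E,E)-farnesylacetone with allyl diethylphosphonoacetate.

Assumption: farnesylacetone is used as the pure (5E,9E) isomer, and bicyclic compounds carry labdane numbering (C18 = equatorial 4α-CH2, C19 = axial 4β-CH3, C20 = 10β-CH3, C17 = exocyclic CH2).

## Route

Step 1
Reactants: 1 (5E,9E)-6,10,14-trimethylpentadeca-5,9,13-trien-2-one ((E,E)-farnesylacetone); 2 prop-2-enyl (diethoxyphosphoryl)acetate (allyl diethylphosphonoacetate)
Product: 3 prop-2-enyl (2E,6E,10E)-3,7,11,15-tetramethylhexadeca-2,6,10,14-tetraenoate (allyl geranylgeranoate)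
Conditions: NaH (1.3 equiv), THF, 0 °C → rt, 16 h; 2E isomer separated from 2Z on SiO2
Reagents that add atoms: none
Why: Horner–Wadsworth–Emmons olefination of a methyl ketone places the ester trans to the long chain (about 4:1 2E:2Z, separable), and the allyl ester is chosen because it can later be removed without touching an acetate.

Step 2
Reactants: 3 allyl geranylgeranoate
Product: 4 prop-2-enyl (2E,6E,10E,14E)-16-hydroxy-3,7,11,15-tetramethylhexadeca-2,6,10,14-tetraenoate
Conditions: SeO2 (0.1 equiv), salicylic acid (0.1 equiv), t-BuOOH (3 equiv), CH2Cl2, 0 °C → rt; stopped at about 60% conversion, 3 recycled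
Reagents that add atoms: tert-butyl hydroperoxide, CC(C)(C)OO (one oxygen atom, passed on through catalytic SeO2, O=[Se]=O)
Why: Catalytic SeO2 allylic oxidation (ene reaction, then [2,3]-sigmatropic shift) prefers the electron-rich, least hindered terminal isopropylidene group and gives only the (E)-CH2OH, the carbon that becomes equatorial C18, while the enoate and allyl alkenes are too unreactive.

Step 3
Reactants: 4 ω-(E)-allylic alcohol
Product: 6 prop-2-enyl (2E,6E,10E)-13-[(2S,3S)-3-(acetoxymethyl)-3-methyloxiran-2-yl]-3,7,11-trimethyltrideca-2,6,10-trienoate, via epoxy alcohol 5 (not isolated)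
Conditions: Ti(OiPr)4 (10 mol %), L-(+)-diethyl tartrate (12 mol %), t-BuOOH (2 equiv, decane), 4 Å MS, CH2Cl2, −20 °C; P(OMe)3, −20 °C; then Ac2O, Et3N, DMAP (cat.), −20 → 0 °C
Reagents that add atoms: tert-butyl hydroperoxide, CC(C)(C)OO; acetic anhydride, CC(=O)OC(C)=O
Why: Katsuki–Sharpless asymmetric epoxidation is hydroxyl-directed, so only the allylic-alcohol alkene of five C=C bonds reacts, L-(+)-tartrate gives the (2S,3S)-epoxide (>95% ee expected; its CH–O carbon is the future C3, S), and in-situ acetylation installs the acetate of the target.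

Step 4
Reactants: 6 (2S,3S)-epoxy acetate
Product: 8 allyl (3S,4R,5R,9S,10R,13E)-18-acetoxy-3-hydroxylabda-8(17),13-dien-15-oate, via trimethylsilyl ether 7 (not isolated)
Conditions: Cp2TiCl2 (0.2 equiv), Mn dust (8 equiv), Me3SiCl (4 equiv), 2,4,6-collidine (7 equiv), dry degassed THF (0.02 M), rt, 16 h; then 1 M HCl, THF, rt, 30 min
Reagents that add atoms: chlorotrimethylsilane, C[Si](C)(C)Cl (Me3Si group of 7 only; it is gone again in 8)
Why: In this titanocene-catalysed epoxypolyene radical cyclisation, Cp2TiCl (trivalent titanium) homolyses the C4–O bond to the tertiary C4 radical, which closes ring A (C4–C5) and then ring B (C10–C9) 6-endo/6-endo through a chair–chair array whose equatorial (3S)-C–O–Ti bond fixes C5 (R), C10 (R) and C9 (S) and whose larger CH2OAc group sits pseudo-equatorial anti to C2 (4R), while the electron-poor β,β-disubstituted enoate stops the cascade at two rings and Cp2TiCl-mediated loss of a C17 hydrogen from the C8 radical gives the exocyclic alkene.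

Step 5
Reactants: 8 3β-alcohol
Product: 9 allyl (3S,4R,5R,9S,10R,13E)-18-acetoxy-3-[(imidazol-1-yl)carbothioyloxy]labda-8(17),13-dien-15-oate
Conditions: 1,1'-thiocarbonyldiimidazole (3 equiv), DMAP (0.3 equiv), ClCH2CH2Cl, 80 °C, 12 h
Reagents that add atoms: 1,1'-thiocarbonyldiimidazole, S=C(n1ccnc1)n1ccnc1
Why: Thioacylation of the only free hydroxyl (first half of a Barton–McCombie deoxygenation) runs without alkoxide formation, so the acetyl group does not migrate from O18 to O3 and no stereocentre is touched.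

Step 6
Reactants: 9 imidazolyl thiocarbonate
Product: 10 allyl (4R,5R,9S,10R,13E)-18-acetoxylabda-8(17),13-dien-15-oate
Conditions: Bu3SnH (2 equiv), AIBN (0.2 equiv), toluene, 100 °C, 2 h
Reagents that add atoms: none
Why: In the Barton–McCombie deoxygenation the stannyl radical adds to C=S, the secondary C3 radical is released and takes hydrogen from Bu3SnH, which erases the C3 control centre while C4, C5, C9 and C10 and all alkenes (none within cyclisation reach of C3) stay as they are.

Step 7
Reactants: 10 allyl ester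
Product: 11 (4R,5R,9S,10R,13E)-18-acetoxylabda-8(17),13-dien-15-oic acid (target)
Conditions: Pd(PPh3)4 (5 mol %), morpholine (5 equiv), THF, rt, 1 h; aqueous citric acid work-up
Reagents that add atoms: none
Why: In this Tsuji–Trost deallylation zerovalent palladium ionises only the allyl ester to a π-allyl complex that morpholine captures, so the neopentyl acetate, the acid-sensitive exocyclic alkene, the 13E-enoate and the four stereocentres are untouched.

## Compound list

1 | (5E,9E)-6,10,14-trimethylpentadeca-5,9,13-trien-2-one | CC(C)=CCC/C(C)=C/CC/C(C)=C/CCC(C)=O | starting material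
2 | prop-2-enyl (diethoxyphosphoryl)acetate | C=CCOC(=O)CP(=O)(OCC)OCC | starting material
3 | prop-2-enyl (2E,6E,10E)-3,7,11,15-tetramethylhexadeca-2,6,10,14-tetraenoate | CC(C)=CCC/C(C)=C/CC/C(C)=C/CC/C(C)=C/C(=O)OCC=C | intermediate
4 | prop-2-enyl (2E,6E,10E,14E)-16-hydroxy-3,7,11,15-tetramethylhexadeca-2,6,10,14-tetraenoate | OC/C(C)=C/CC/C(C)=C/CC/C(C)=C/CC/C(C)=C/C(=O)OCC=C | intermediate
5 | prop-2-enyl (2E,6E,10E)-13-[(2S,3S)-3-(hydroxymethyl)-3-methyloxiran-2-yl]-3,7,11-trimethyltrideca-2,6,10-trienoate | OC[C@]1(C)O[C@H]1CC/C(C)=C/CC/C(C)=C/CC/C(C)=C/C(=O)OCC=C | intermediate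
6 | prop-2-enyl (2E,6E,10E)-13-[(2S,3S)-3-(acetoxymethyl)-3-methyloxiran-2-yl]-3,7,11-trimethyltrideca-2,6,10-trienoate | CC(=O)OC[C@]1(C)O[C@H]1CC/C(C)=C/CC/C(C)=C/CC/C(C)=C/C(=O)OCC=C | intermediate
7 | allyl (3S,4R,5R,9S,10R,13E)-18-acetoxy-3-(trimethylsilyloxy)labda-8(17),13-dien-15-oate | C=C1CC[C@H]2[C@](C)(COC(C)=O)[C@@H](O[Si](C)(C)C)CC[C@]2(C)[C@H]1CC/C(C)=C/C(=O)OCC=C | intermediate
8 | allyl (3S,4R,5R,9S,10R,13E)-18-acetoxy-3-hydroxylabda-8(17),13-dien-15-oate (3β-OH and 4α-CH2OAc equatorial, 4β-CH3 and 10β-CH3 axial, 5α-H, 9α-H) | C=C1CC[C@H]2[C@](C)(COC(C)=O)[C@@H](O)CC[C@]2(C)[C@H]1CC/C(C)=C/C(=O)OCC=C | intermediate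
9 | allyl (3S,4R,5R,9S,10R,13E)-18-acetoxy-3-[(imidazol-1-yl)carbothioyloxy]labda-8(17),13-dien-15-oate | C=C1CC[C@H]2[C@](C)(COC(C)=O)[C@@H](OC(=S)n3ccnc3)CC[C@]2(C)[C@H]1CC/C(C)=C/C(=O)OCC=C | intermediate
10 | allyl (4R,5R,9S,10R,13E)-18-acetoxylabda-8(17),13-dien-15-oate | C=C1CC[C@H]2[C@](C)(COC(C)=O)CCC[C@]2(C)[C@H]1CC/C(C)=C/C(=O)OCC=C | intermediate
11 | (4R,5R,9S,10R,13E)-18-acetoxylabda-8(17),13-dien-15-oic acid | C=C1CC[C@H]2[C@](C)(COC(C)=O)CCC[C@]2(C)[C@H]1CC/C(C)=C/C(=O)O | target

## Step count, risks and fallbacks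

Total step count: 7. Longest linear sequence: 7 (1 → 11).

**First risk, step 4.**
- The C4 radical is planar, so some 4-epimer (19-acetoxy series) can form.
- The tertiary C8 radical can add 5-exo to C13 of the enoate.
- Capture of the C4 radical by Cp2TiCl would expel acetate.

The fallback leaves the radical manifold for the cationic one. It sets out from 6 and comes back at 8. Compound 6 is treated with MeAlCl2 (3 equiv) in CH2Cl2 at −78 °C, so that the C4–O bond is broken by backside attack of the C5=C10 alkene (epoxide-initiated cation–olefin bicyclisation). C4 is then set stereospecifically: the CH2OAc group trans to C2 on the epoxide ends equatorial. The enoate is inert to carbocations. The price is unselective proton loss from the C8 cation. Compound 8 must therefore be separated on AgNO3-impregnated silica from its endocyclic isomer, allyl (3S,4R,5R,9S,10R,13E)-18-acetoxy-3-hydroxylabda-7,13-dien-15-oate F1.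

**Second risk, step 2.** Three trisubstituted alkenes compete and over-oxidation occurs, so only about 35–45% of 4 is expected.

The fallback replaces C–H oxidation by cutting and rebuilding the chain end. It sets out from 3 and comes back at 4.
- NBS in THF–water adds selectively at the terminal alkene. This gives allyl (2E,6E,10E)-14-bromo-15-hydroxy-3,7,11,15-tetramethylhexadeca-2,6,10-trienoate F2.
- K2CO3 in 2-propanol closes F2 to the racemic allyl (2E,6E,10E)-14,15-epoxy-3,7,11,15-tetramethylhexadeca-2,6,10-trienoate F3.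
- H5IO6 in THF–water cleaves F3 to allyl (2E,6E,10E)-3,7,11-trimethyl-14-oxotetradeca-2,6,10-trienoate F4.
- Wittig reaction of F4 with 2-(triphenylphosphoranylidene)propanal in toluene at 80 °C gives allyl (2E,6E,10E,14E)-3,7,11,15-tetramethyl-16-oxohexadeca-2,6,10,14-tetraenoate F5.
- NaBH4 and CeCl3·7H2O in MeOH at 0 °C reduce F5 1,2 to 4.

**Third risk, step 5.** The 3β-hydroxyl lies next to the quaternary C4, so thioacylation may be slow. Long heating with imidazole could also shift the acetyl group.

The fallback removes the oxygen through the carbonyl oxidation level and not by a radical. It sets out from 8 and comes back at 10.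
- Dess–Martin periodinane in CH2Cl2 gives allyl (4R,5R,9S,10R,13E)-18-acetoxy-3-oxolabda-8(17),13-dien-15-oate F6. This ketone cannot eliminate acetate because C4 bears no hydrogen.
- TsNHNH2 with catalytic AcOH in EtOH gives the p-toluenesulfonylhydrazone of that ketone F7 (C=N geometry not fixed).
- Catecholborane in CHCl3 at −10 °C, then NaOAc·3H2O at reflux, reduces F7 to the methylene compound 10. The alkenes are not hydroborated at that temperature.

## Further compounds

F1 | step 4 | allyl (3S,4R,5R,9S,10R,13E)-18-acetoxy-3-hydroxylabda-7,13-dien-15-oate | CC1=CC[C@H]2[C@](C)(COC(C)=O)[C@@H](O)CC[C@]2(C)[C@H]1CC/C(C)=C/C(=O)OCC=C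
F2 | step 2 | allyl (2E,6E,10E)-14-bromo-15-hydroxy-3,7,11,15-tetramethylhexadeca-2,6,10-trienoate (racemic) | CC(C)(O)C(Br)CC/C(C)=C/CC/C(C)=C/CC/C(C)=C/C(=O)OCC=C
F3 | step 2 | allyl (2E,6E,10E)-14,15-epoxy-3,7,11,15-tetramethylhexadeca-2,6,10-trienoate (racemic) | CC1(C)OC1CC/C(C)=C/CC/C(C)=C/CC/C(C)=C/C(=O)OCC=C
F4 | step 2 | allyl (2E,6E,10E)-3,7,11-trimethyl-14-oxotetradeca-2,6,10-trienoate | O=CCC/C(C)=C/CC/C(C)=C/CC/C(C)=C/C(=O)OCC=C
F5 | step 2 | allyl (2E,6E,10E,14E)-3,7,11,15-tetramethyl-16-oxohexadeca-2,6,10,14-tetraenoate | O=C/C(C)=C/CC/C(C)=C/CC/C(C)=C/CC/C(C)=C/C(=O)OCC=C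
F6 | step 5 | allyl (4R,5R,9S,10R,13E)-18-acetoxy-3-oxolabda-8(17),13-dien-15-oate | C=C1CC[C@H]2[C@](C)(COC(C)=O)C(=O)CC[C@]2(C)[C@H]1CC/C(C)=C/C(=O)OCC=C
F7 | step 5 | p-toluenesulfonylhydrazone of allyl (4R,5R,9S,10R,13E)-18-acetoxy-3-oxolabda-8(17),13-dien-15-oate | C=C1CC[C@H]2[C@](C)(COC(C)=O)C(=NNS(=O)(=O)c3ccc(C)cc3)CC[C@]2(C)[C@H]1CC/C(C)=C/C(=O)OCC=C
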